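**Retrosynthetic overview**
- The target is cut at the exocyclic C5=CH bond into a 3-aryltetronic acid and a chiral dihydrobenzofuran aldehyde, joined last by a Z-selective vinylogous aldol condensation.
- Key disconnection: the O1–C2 bond of the dihydrobenzofuran, made by a phenol-directed catalytic asymmetric epoxidation of 4-hydroxy-3-prenylbenzaldehyde followed by invertive 5-exo ring closure; this C–O event sets the only stereocenter.
- The 3-aryltetronic acid comes from conjugate addition of tetronic acid to 2-prenyl-1,4-benzoquinone, itself made from 1,4-dimethoxybenzene and prenyl bromide.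
- Ring order: the dihydrobenzofuran ring is closed first; the hydroquinone ring arises by aromatisation of the quinone adduct; the butenolide ring is bought as tetronic acid. No protecting groups are used.

Assumption: the SMILES is read as 2R at the dihydrobenzofuran carbon and Z at the exocyclic alkene; in step 2 the ligand antipode used is whichever is found to give the S epoxide, since the sense of induction on this new substrate class cannot be predicted with certainty.

**Step 1**
Reactants: 1 4-hydroxybenzaldehyde; 2 prenyl bromide (1-bromo-3-methylbut-2-ene)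
Product: 3 4-hydroxy-3-(3-methylbut-2-en-1-yl)benzaldehyde
Conditions: KOH (1.0 equiv), H2O, rt, 24 h, 2 added dropwise; chromatography to remove the O-prenyl ether
Reagents that add atoms: none
Why: Ortho C-alkylation of a phenoxide in water (hydrogen bonding shields the oxygen) by SN2 attack on prenyl bromide is a known, modest-yielding but one-step entry to this ortho-prenylphenol; no stereocenter is formed.

**Step 2**
Reactants: 3 4-hydroxy-3-(3-methylbut-2-en-1-yl)benzaldehyde
Product: 5 (2R)-2-(2-hydroxypropan-2-yl)-2,3-dihydro-1-benzofuran-5-carbaldehyde, via (S)-epoxyphenol 4 (not isolated)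
Conditions: Hf(OtBu)4 (10 mol%), bis-hydroxamic acid ligand L* (11 mol%; trans-N,N'-dihydroxy-N,N'-bis[2,2-bis(3,5-di-tert-butylphenyl)acetyl]cyclohexane-1,2-diamine, enantiomer giving the S epoxide), PhCMe2OOH (1.5 equiv), 4 Å MS, toluene, 0 °C; aq. Na2S2O3 wash; then K2CO3 (0.2 equiv), MeOH, rt
Reagents that add atoms: cumene hydroperoxide, CC(C)(OO)c1ccccc1
Why: Proposed new method: a phenol-directed asymmetric epoxidation in which the acidic phenol and the hydroperoxide both bind the chiral tetravalent hafnium bis-hydroxamate, so oxygen is delivered intramolecularly to one face of the prenyl alkene (three atoms from the bound oxygen, a bishomoallylic geometry) to give the S epoxide, and the phenoxide then opens it 5-exo at the secondary carbon by SN2 with inversion to set 2R; the closest known reactions are the Hf(OtBu)4 or Zr(OtBu)4/bis-hydroxamic acid epoxidation of homoallylic and bishomoallylic aliphatic alcohols with cumene hydroperoxide and the racemic VO(acac)2/tBuOOH epoxidation–cyclisation of 2-allylphenols.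

**Step 3**
Reactants: 6 1,4-dimethoxybenzene; 2 prenyl bromide
Product: 8 1,4-dimethoxy-2-(3-methylbut-2-en-1-yl)benzene, via aryllithium 7 (not isolated)
Conditions: n-BuLi (1.1 equiv), TMEDA (1.1 equiv), THF, 0 °C, 1 h; then 2 (1.2 equiv), −78 °C to rt
Reagents that add atoms: none
Why: Directed ortho-lithiation next to a methoxy group followed by SN2 alkylation of the aryllithium at the primary carbon of prenyl bromide is a standard route to prenylated dimethoxyarenes; no stereocenter is formed.

**Step 4**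
Reactants: 8 1,4-dimethoxy-2-(3-methylbut-2-en-1-yl)benzene
Product: 9 2-(3-methylbut-2-en-1-yl)cyclohexa-2,5-diene-1,4-dione (2-prenyl-1,4-benzoquinone)
Conditions: (NH4)2Ce(NO3)6 (2.5 equiv), MeCN/H2O 2:1, 0 °C, 20 min
Reagents that add atoms: water, O
Why: Oxidative demethylation of a 1,4-dimethoxyarene by tetravalent cerium (arene radical cation, ipso attack of water, loss of methanol) is fast and leaves the isolated trisubstituted alkene untouched.

**Step 5**
Reactants: 9 2-prenyl-1,4-benzoquinone; 10 tetronic acid (4-hydroxyfuran-2(5H)-one)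
Product: 11 3-[2,5-dihydroxy-4-(3-methylbut-2-en-1-yl)phenyl]-4-hydroxyfuran-2(5H)-one
Conditions: 10 (2.0 equiv), NaOAc (0.2 equiv), degassed MeCN/H2O 4:1, 0 °C to rt, 9 added over 2 h; aq. Na2S2O4 wash
Reagents that add atoms: none
Why: Michael addition of the tetronate C3 carbon to the quinone and tautomerisation gives the hydroquinone; the alkyl group makes the remote carbonyl less electrophilic, so attack is expected para to prenyl as in Nenitzescu-type additions to alkylquinones, while excess 10 and the reductive wash limit quinone–hydroquinone redox exchange.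

**Step 6**
Reactants: 11 3-[2,5-dihydroxy-4-(3-methylbut-2-en-1-yl)phenyl]-4-hydroxyfuran-2(5H)-one; 5 (2R)-2-(2-hydroxypropan-2-yl)-2,3-dihydro-1-benzofuran-5-carbaldehyde
Product: 13 (5Z)-3-[2,5-dihydroxy-4-(3-methylbut-2-en-1-yl)phenyl]-4-hydroxy-5-{[(2R)-2-(2-hydroxypropan-2-yl)-2,3-dihydro-1-benzofuran-5-yl]methylidene}furan-2(5H)-one (CNP0601419.1), via aldol adduct 12 (not isolated)
Conditions: 5 (1.1 equiv), DBU (1,8-diazabicyclo[5.4.0]undec-7-ene, 4 equiv), degassed MeCN, Ar, rt to 50 °C; then 1 M aq. citric acid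
Reagents that add atoms: none
Why: Vinylogous aldol condensation at C5 of the tetronate (C3 is blocked by the aryl group) followed by E1cB loss of water under thermodynamic control gives the Z-ylidene (aryl syn to the ring oxygen, away from the C4 oxygen); the 2R centre carried in from 5 is not touched.

**Compound list**
1 | 4-hydroxybenzaldehyde | O=Cc1ccc(O)cc1 | starting material
2 | prenyl bromide (1-bromo-3-methylbut-2-ene) | CC(C)=CCBr | starting material
3 | 4-hydroxy-3-(3-methylbut-2-en-1-yl)benzaldehyde | CC(C)=CCc1cc(C=O)ccc1O | intermediate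
4 | 3-{[(2S)-3,3-dimethyloxiran-2-yl]methyl}-4-hydroxybenzaldehyde | O=Cc1ccc(O)c(C[C@@H]2OC2(C)C)c1 | intermediate
5 | (2R)-2-(2-hydroxypropan-2-yl)-2,3-dihydro-1-benzofuran-5-carbaldehyde | O=Cc1ccc2c(c1)C[C@H](C(C)(C)O)O2 | intermediate
6 | 1,4-dimethoxybenzene | COc1ccc(OC)cc1 | starting material
7 | (2,5-dimethoxyphenyl)lithium | [Li]c1cc(OC)ccc1OC | intermediate
8 | 1,4-dimethoxy-2-(3-methylbut-2-en-1-yl)benzene | COc1ccc(OC)c(CC=C(C)C)c1 | intermediate
9 | 2-(3-methylbut-2-en-1-yl)cyclohexa-2,5-diene-1,4-dione | CC(C)=CCC1=CC(=O)C=CC1=O | intermediate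
10 | tetronic acid (4-hydroxyfuran-2(5H)-one) | O=C1OCC(O)=C1 | starting material
11 | 3-[2,5-dihydroxy-4-(3-methylbut-2-en-1-yl)phenyl]-4-hydroxyfuran-2(5H)-one | CC(C)=CCc1cc(O)c(C2=C(O)COC2=O)cc1O | intermediate
12 | 3-[2,5-dihydroxy-4-(3-methylbut-2-en-1-yl)phenyl]-4-hydroxy-5-{hydroxy[(2R)-2-(2-hydroxypropan-2-yl)-2,3-dihydro-1-benzofuran-5-yl]methyl}furan-2(5H)-one (mixture of diastereomers at the two new centres) | CC(C)=CCc1cc(O)c(C2=C(O)C(C(O)c3ccc4c(c3)C[C@H](C(C)(C)O)O4)OC2=O)cc1O | intermediate
13 | (5Z)-3-[2,5-dihydroxy-4-(3-methylbut-2-en-1-yl)phenyl]-4-hydroxy-5-{[(2R)-2-(2-hydroxypropan-2-yl)-2,3-dihydro-1-benzofuran-5-yl]methylidene}furan-2(5H)-one | CC(C)=CCc1cc(O)c(C2=C(O)/C(=C/c3ccc4c(c3)C[C@H](C(C)(C)O)O4)OC2=O)cc1O | target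

**Totals**
Total step count: 6. Longest linear sequence: 4 steps (steps 3, 4, 5, 6 from 1,4-dimethoxybenzene); the aldehyde arm is 2 steps (steps 1, 2) and joins in step 6.

**Steps most likely to fail, with fallbacks**

Step 2 (the proposed new epoxidation–cyclisation). The risks are low enantioselectivity with a phenol as the directing group, oxidation of the aldehyde by the hydroperoxide, and 6-endo opening to the chromanol before the basic stage. The fallback uses known chemistry, sets out from 3 and comes back at 5. Compound 3 is silylated (iPr3SiCl, imidazole, DMF) to 3-(3-methylbut-2-en-1-yl)-4-[(triisopropylsilyl)oxy]benzaldehyde F1. Shi epoxidation with the enantiomer of the fructose-derived ketone (1,2:4,5-di-O-isopropylidene-L-erythro-2,3-hexodiulo-2,6-pyranose, 30 mol%), KHSO5 (as 2KHSO5·KHSO4·K2SO4), K2CO3 buffer, MeCN/dimethoxymethane/H2O, 0 °C, gives the S epoxide silyl ether F2. Bu4NF in THF at 0 °C then frees the phenoxide, which opens the epoxide 5-exo with inversion to give 5.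

Step 5 (quinone Michael addition). The risks are the regioisomer from attack meta to prenyl, redox exchange between product hydroquinone and quinone 9, and over-addition. The fallback builds the butenolide on an aryl ring that already carries the correct substitution; it sets out from prenyl bromide 2 and comes back at 11. Commercial 2,5-dibromobenzene-1,4-diol F3 is protected (MOMCl, iPr2NEt, CH2Cl2) as 1,4-dibromo-2,5-bis(methoxymethoxy)benzene F4. One bromine–lithium exchange (n-BuLi 1.0 equiv, THF, −78 °C) gives [4-bromo-2,5-bis(methoxymethoxy)phenyl]lithium F5, which is alkylated by 2 to 1-bromo-2,5-bis(methoxymethoxy)-4-(3-methylbut-2-en-1-yl)benzene F6. Coupling with the Reformatsky reagent BrZnCH2CO2Et under Pd(dba)2 and Q-Phos (1,2,3,4,5-pentaphenyl-1'-(di-tert-butylphosphino)ferrocene) in THF gives ethyl 2-[2,5-bis(methoxymethoxy)-4-(3-methylbut-2-en-1-yl)phenyl]acetate F7. Methyl glycolate and KOtBu in DMF effect transesterification to methyl 2-({[2,5-bis(methoxymethoxy)-4-(3-methylbut-2-en-1-yl)phenyl]acetyl}oxy)acetate F8, which undergoes Dieckmann closure in the same flask to 3-[2,5-bis(methoxymethoxy)-4-(3-methylbut-2-en-1-yl)phenyl]-4-hydroxyfuran-2(5H)-one F9. 2 M HCl in MeOH at rt removes both MOM groups to give 11.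

Step 6 (direct aldol condensation of two unprotected polyhydroxy partners). The risks are sluggish C5 nucleophilicity of the tetronate under an amine base, air oxidation of the hydroquinone, and E/Z mixtures. The fallback switches to a silyloxyfuran vinylogous Mukaiyama aldol; it sets out from 11 and 5 and comes back at 12. Compound 11 is persilylated (Me3SiCl, Et3N, then Me3SiOTf, CH2Cl2) to 3-[4-(3-methylbut-2-en-1-yl)-2,5-bis(trimethylsilyloxy)phenyl]-2,4-bis(trimethylsilyloxy)furan F10. Aldehyde 5 is silylated (Me3SiCl, imidazole) to (2R)-2-[2-(trimethylsilyloxy)propan-2-yl]-2,3-dihydro-1-benzofuran-5-carbaldehyde F11. Me3SiOTf-catalysed addition of F10 through C5 to F11 in CH2Cl2 at −78 °C gives the pentasilylated aldol adduct F12. Work-up with 1 M HCl in THF at 0 °C removes the silyl groups to give 12, now isolated, which is dehydrated to 13 with DBU in MeCN as in the second half of step 6.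

**Further compounds**
F1 | step 2 | 3-(3-methylbut-2-en-1-yl)-4-[(triisopropylsilyl)oxy]benzaldehyde | CC(C)=CCc1cc(C=O)ccc1O[Si](C(C)C)(C(C)C)C(C)C
F2 | step 2 | 3-{[(2S)-3,3-dimethyloxiran-2-yl]methyl}-4-[(triisopropylsilyl)oxy]benzaldehyde | CC(C)[Si](Oc1ccc(C=O)cc1C[C@@H]1OC1(C)C)(C(C)C)C(C)C
F3 | step 5 | 2,5-dibromobenzene-1,4-diol | Oc1cc(Br)c(O)cc1Br
F4 | step 5 | 1,4-dibromo-2,5-bis(methoxymethoxy)benzene | COCOc1cc(Br)c(OCOC)cc1Br
F5 | step 5 | [4-bromo-2,5-bis(methoxymethoxy)phenyl]lithium | [Li]c1cc(OCOC)c(Br)cc1OCOC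
F6 | step 5 | 1-bromo-2,5-bis(methoxymethoxy)-4-(3-methylbut-2-en-1-yl)benzene | CC(C)=CCc1cc(OCOC)c(Br)cc1OCOC
F7 | step 5 | ethyl 2-[2,5-bis(methoxymethoxy)-4-(3-methylbut-2-en-1-yl)phenyl]acetate | CCOC(=O)Cc1cc(OCOC)c(CC=C(C)C)cc1OCOC
F8 | step 5 | methyl 2-({[2,5-bis(methoxymethoxy)-4-(3-methylbut-2-en-1-yl)phenyl]acetyl}oxy)acetate | COC(=O)COC(=O)Cc1cc(OCOC)c(CC=C(C)C)cc1OCOC
F9 | step 5 | 3-[2,5-bis(methoxymethoxy)-4-(3-methylbut-2-en-1-yl)phenyl]-4-hydroxyfuran-2(5H)-one | CC(C)=CCc1cc(OCOC)c(C2=C(O)COC2=O)cc1OCOC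
F10 | step 6 | 3-[4-(3-methylbut-2-en-1-yl)-2,5-bis(trimethylsilyloxy)phenyl]-2,4-bis(trimethylsilyloxy)furan | CC(C)=CCc1cc(O[Si](C)(C)C)c(cc1O[Si](C)(C)C)-c1c(O[Si](C)(C)C)coc1O[Si](C)(C)C
F11 | step 6 | (2R)-2-[2-(trimethylsilyloxy)propan-2-yl]-2,3-dihydro-1-benzofuran-5-carbaldehyde | O=Cc1ccc2c(c1)C[C@H](C(C)(C)O[Si](C)(C)C)O2
F12 | step 6 | 3-[4-(3-methylbut-2-en-1-yl)-2,5-bis(trimethylsilyloxy)phenyl]-4-(trimethylsilyloxy)-5-{(trimethylsilyloxy)[(2R)-2-[2-(trimethylsilyloxy)propan-2-yl]-2,3-dihydro-1-benzofuran-5-yl]methyl}furan-2(5H)-one | CC(C)=CCc1cc(O[Si](C)(C)C)c(C2=C(O[Si](C)(C)C)C(C(O[Si](C)(C)C)c3ccc4c(c3)C[C@H](C(C)(C)O[Si](C)(C)C)O4)OC2=O)cc1O[Si](C)(C)C
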